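**Plan**

1. Numbering and feature: ring C1 (C=O), C2=C3, C4 (OMe), C5 (CH2), C6 (quaternary); chain C8 (CHMe, methyl carbon C10) and C7 (CHOAc–aryl); the allyl CH2 on C6 is C9. The ring is a cyclohex-2-ene with oxygen on both allylic carbons (C1, C4) and the quaternary C6 beside the C5 methylene, the retron of a 1,4-dioxygenated butadiene plus a 1,1-disubstituted carbonyl-activated alkene.
2. Retrosynthesis cuts C1–C6 and C4–C5 (Diels–Alder), then C7–C8 (aldol). The allyl group is traced to the activating carbonyl carbon C9, and the C8 methyl to C10 held as the O–CH2 of a lactone.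
3. Forward: an anti-aldol joins the aryl carbinol C7 to a succinate (C10–C8–C6–C9); the chain is closed to a γ-lactone and methylenated at C6. The cyclohexene then arises by the [4+2] step; C4 is inverted and methylated, the lactone is unravelled to allyl and methyl, C1 is oxidised and C7 acetylated.
4. Stereochemistry: C8 and C7 come from the oxazolidinone-controlled anti-aldol. C6 comes from the diene adding to the methylene face anti to the C7 arm of the ring-locked lactone. C1/C4 are cis from the E,E-diene and cis to C9 from endo addition, so C4 is corrected by one Mitsunobu inversion and C1 ends as the ketone.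
5. The dienophile is the α-methylene lactone rather than an open-chain 2-methylene aldehyde. In the open chain the face of addition would depend on a rotamer about C6–C8, and the likely rotamer exposes the wrong face; the ring leaves only C8–H on one face.

Key step: step 6

**Route**

Step 1
Reactants: 1 (R)-4-benzyl-1,3-oxazolidin-2-one; 2 methyl 4-chloro-4-oxobutanoate
Product: 3 methyl 4-[(4R)-4-benzyl-2-oxo-1,3-oxazolidin-3-yl]-4-oxobutanoate
Conditions: Et3N, DMAP (cat.), CH2Cl2, 0 °C → rt
Reagents that add atoms: none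
Why: DMAP-catalysed N-acylation of the oxazolidinone by the acid chloride is routine and attaches the auxiliary that will control C8 and C7.

Step 2
Reactants: 3 methyl 4-[(4R)-4-benzyl-2-oxo-1,3-oxazolidin-3-yl]-4-oxobutanoate; 4 3,4,5-trimethoxybenzaldehyde
Product: 5 methyl (3S,4R)-3-{[(4R)-4-benzyl-2-oxo-1,3-oxazolidin-3-yl]carbonyl}-4-(trimethylsilyloxy)-4-(3,4,5-trimethoxyphenyl)butanoate
Conditions: MgCl2 (0.2 equiv), Et3N, Me3SiCl, EtOAc, rt
Reagents that add atoms: chlorotrimethylsilane, C[Si](C)(C)Cl
Why: MgCl2-catalysed direct anti-aldol reaction of an N-acyloxazolidinone with an aromatic aldehyde, in which soft enolisation of the chelated imide gives the Z-enolate, the aldehyde adds to the enolate face opposite the benzyl group (C8, S) through a boat-like transition state that gives the 2,3-anti relationship (C7, R), and silylation of the aldolate turns the catalyst over.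

Step 3
Reactants: 5 anti-aldol adduct as trimethylsilyl ether
Product: 7 methyl (3S,4R)-3-{[(4R)-4-benzyl-2-oxo-1,3-oxazolidin-3-yl]carbonyl}-4-(tert-butyldimethylsilyloxy)-4-(3,4,5-trimethoxyphenyl)butanoate, via free aldol alcohol 6 (not isolated)
Conditions: citric acid (cat.), MeOH, 0 °C; evaporation; t-BuMe2SiOTf, 2,6-lutidine, CH2Cl2, −78 → 0 °C
Reagents that add atoms: tert-butyldimethylsilyl trifluoromethanesulfonate, CC(C)(C)[Si](C)(C)OS(=O)(=O)C(F)(F)F
Why: Mild acidic methanolysis removes the labile trimethylsilyl group and immediate silyl ether formation with the silyl triflate installs the robust silyl ether before the γ-hydroxy ester can lactonise onto C9; no stereocentre is touched.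

Step 4
Reactants: 7 silyl-protected aldol imide
Product: 9 (4R)-4-[(R)-(tert-butyldimethylsilyloxy)(3,4,5-trimethoxyphenyl)methyl]oxolan-2-one, via hydroxy ester 8 (not isolated)
Conditions: NaBH4, THF–H2O (4:1), 0 °C → rt; then pyridinium p-toluenesulfonate (cat.), CH2Cl2, rt
Reagents that add atoms: none
Why: Borohydride reduction of the N-acyloxazolidinone (reductive auxiliary cleavage) spares the methyl ester, and the freed primary alcohol closes the γ-lactone by intramolecular transesterification, which puts the future C8 methyl carbon C10 into the ring.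

Step 5
Reactants: 9 γ-lactone
Product: 12 (4R)-4-[(R)-(tert-butyldimethylsilyloxy)(3,4,5-trimethoxyphenyl)methyl]-3-methylideneoxolan-2-one, via Mannich base 10 (not isolated), via methiodide 11 (not isolated)
Conditions: LiN(i-Pr)2, THF, −78 °C; Me2N=CH2 iodide, −78 °C → rt; MeI, MeOH, rt; aq. NaHCO3, CH2Cl2
Reagents that add atoms: N,N-dimethylmethylideneammonium iodide (Eschenmoser's salt), C=[N+](C)C.[I-]
Why: α-Methylenation of a lactone by Mannich reaction of its lithium enolate with Eschenmoser's salt, N-quaternisation and base-induced elimination of trimethylamine; the transient stereocentre at C6 disappears in the elimination.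

Step 6
Reactants: 12 α-methylene lactone; 13 (1E,3E)-buta-1,3-diene-1,4-diyl diacetate
Product: 14 spirolactone cycloadduct, 6,9-diacetoxy-4-[(R)-(tert-butyldimethylsilyloxy)(3,4,5-trimethoxyphenyl)methyl]-2-oxaspiro[4.5]dec-7-en-1-one; the acetoxy groups on C1 and C4 are cis to each other and to the lactone carbonyl carbon C9, trans to ring carbon C8; C6 configured as in the target
Conditions: 13 (3 equiv), 2,6-di-tert-butyl-4-methylphenol (cat.), toluene, 130 °C, sealed tube
Reagents that add atoms: none
Why: Concerted, suprafacial, normal-demand [4+2] cycloaddition (Diels–Alder) between the E,E-diene and the exocyclic lactone-activated alkene; the closest known cases are the thermal additions of (E,E)-1,4-diacyloxybutadienes to acrylic dienophiles and of α-methylene-γ-butyrolactones to dienes. The cyclohexene ring closes in one step by forming C1–C6 and C4–C5, which makes C6 a spiro centre. C1 and C4 come out cis to each other because both acetoxy groups are E on the diene; their relation to C6 follows from the endo orientation of the lactone carbonyl (Alder rule, and the sp3 ring carbon C8 with its hydrogen avoids the space under the diene), so both acetoxy groups end up cis to C9. The configuration of C6 is set by the face of the methylene group that is attacked: the five-membered ring holds C10 in the plane of the alkene and leaves only C8–H on one face and the bulky aryl(silyloxy)methyl arm on the other, so the diene adds anti to that arm and gives the C6 configuration of the target. The step therefore needs facial selectivity (secured by the ring-locked C8 substituent, which an open-chain rotamer could not guarantee) and endo selectivity (electronic, and relevant only to C4, which step 8 inverts). Excess diene and a radical inhibitor counter the modest reactivity of the pair.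

Step 7
Reactants: 14 spirolactone diacetate
Product: 15 spirolactone diol (C1-OH and C4-OH cis to each other and to C9)
Conditions: K2CO3 (cat.), MeOH, 0 °C
Reagents that add atoms: none
Why: Base-catalysed transesterification with methanol removes both acetates, and the spiro-γ-lactone, which has no α-hydrogen and is favoured over its open hydroxy ester, should survive brief exposure at 0 °C.

Step 8
Reactants: 15 spirolactone diol
Product: 16 C4 4-nitrobenzoate with inverted C4 (ester oxygen now trans to C9 and cis to C8), C1-OH free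
Conditions: 4-O2NC6H4CO2H, PPh3, i-PrO2CN=NCO2i-Pr, THF, 0 °C
Reagents that add atoms: 4-nitrobenzoic acid, O=C(O)c1ccc(cc1)[N+](=O)[O-]
Why: Mitsunobu esterification (SN2 at the alkoxyphosphonium ion) inverts C4 to the configuration of the target, and only the unhindered C4 hydroxyl reacts because the C1 hydroxyl is neopentylic, next to the spiro centre.

Step 9
Reactants: 16 C4 4-nitrobenzoate
Product: 17 C1 triethylsilyl ether of 16
Conditions: Et3SiOTf, 2,6-lutidine, CH2Cl2, −78 → 0 °C
Reagents that add atoms: triethylsilyl trifluoromethanesulfonate, CC[Si](CC)(CC)OS(=O)(=O)C(F)(F)F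
Why: Silyl ether formation with the reactive triflate caps the hindered C1 hydroxyl so that it cannot trigger retro-aldol cleavage of the C1–C6 bond once C9 becomes an aldehyde.

Step 10
Reactants: 17 silyl-protected 4-nitrobenzoate
Product: 18 C4 alcohol (4R, as in the target), C1-OSiEt3, lactone intact
Conditions: K2CO3 (cat.), MeOH, 0 °C
Reagents that add atoms: none
Why: Transesterification with methanol cleaves the activated 4-nitrobenzoate at the acyl carbon, so the C4 configuration is retained.

Step 11
Reactants: 18 C4 alcohol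
Product: 19 C4 methyl ether (lactone, C1-OSiEt3, C7-OSiMe2t-Bu)
Conditions: NaH, MeI, THF, 0 °C → rt
Reagents that add atoms: iodomethane, CI
Why: Williamson ether synthesis at the unhindered C4 alkoxide; the lactone has no enolisable hydrogen and the alkoxide is trans to the lactone carbonyl, so translactonisation cannot occur.

Step 12
Reactants: 19 lactone methyl ether
Product: 20 lactol (C9 hemiacetal, anomeric mixture)
Conditions: i-Bu2AlH, CH2Cl2, −78 °C
Reagents that add atoms: none
Why: Partial reduction of a lactone to the lactol, whose tetrahedral aluminium alkoxide is stable at −78 °C; silyl ethers, the methyl ether and both alkenes are inert.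

Step 13
Reactants: 20 lactol
Product: 21 enol ether alcohol (C6–CH=CH–OMe, E/Z mixture; C8–CH2OH free)
Conditions: Ph3P(CH2OMe)Cl, KN(SiMe3)2, THF, 0 → 40 °C
Reagents that add atoms: (methoxymethyl)triphenylphosphonium chloride, COC[P+](c1ccccc1)(c1ccccc1)c1ccccc1.[Cl-]
Why: Wittig methoxymethylenation of the open hydroxy-aldehyde form of the lactol adds the middle carbon of the allyl group and releases the primary alcohol on C10.

Step 14
Reactants: 21 enol ether alcohol
Product: 22 C10 4-methylbenzenesulfonate of 21
Conditions: TsCl, pyridine, DMAP (cat.), CH2Cl2, 0 °C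
Reagents that add atoms: 4-methylbenzenesulfonyl chloride, Cc1ccc(cc1)S(Cl)(=O)=O
Why: Sulfonylation of the only free hydroxyl, a primary one, under basic conditions that leave the acid-sensitive enol ether untouched.

Step 15
Reactants: 22 tosylate
Product: 23 C8-methyl enol ether (C10 now CH3)
Conditions: LiBHEt3, THF, 0 °C → rt
Reagents that add atoms: none
Why: SN2 hydride displacement of a primary sulfonate by LiBHEt3 (reductive deoxygenation) converts the former lactone O–CH2 into the C8 methyl group without affecting C8.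

Step 16
Reactants: 23 C8-methyl enol ether
Product: 24 bicyclic lactol formed from C6–CH2–CHO and the cis C1 hydroxyl (anomeric mixture)
Conditions: 0.5 M aq. HCl, THF, 0 °C → rt
Reagents that add atoms: water, O
Why: Acid hydrolysis of the enol ether gives the homologated aldehyde, and simultaneous loss of the triethylsilyl group lets the cis C1 hydroxyl close a five-membered lactol; the more robust secondary tert-butyldimethylsilyl ether should survive the dilute acid.

Step 17
Reactants: 24 bicyclic lactol
Product: 25 allyl alcohol (megaphone skeleton with C1-OH and C7-OSiMe2t-Bu)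
Conditions: Ph3PCH3Br, KN(SiMe3)2, THF, 0 °C → rt
Reagents that add atoms: methyltriphenylphosphonium bromide, C[P+](c1ccccc1)(c1ccccc1)c1ccccc1.[Br-]
Why: Wittig methylenation of the lactol through its open aldehyde form completes the allyl group; the aldehyde is γ to the C1 oxygen, so retro-aldol cleavage is not possible.

Step 18
Reactants: 25 allyl alcohol
Product: 26 megaphone tert-butyldimethylsilyl ether
Conditions: Dess–Martin periodinane, CH2Cl2, rt
Reagents that add atoms: none
Why: Dess–Martin oxidation of the hindered allylic C1 alcohol gives the enone under neutral conditions in which C4, C6, C7 and C8 cannot epimerise.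

Step 19
Reactants: 26 megaphone silyl ether
Product: 27 megaphone
Conditions: HF·pyridine, pyridine, THF, 0 °C → rt
Reagents that add atoms: none
Why: Fluoride-mediated desilylation frees the benzylic C7 hydroxyl under buffered, weakly acidic conditions that spare the enone and the allylic methyl ether.

Step 20
Reactants: 27 megaphone
Product: 28 megaphone acetate
Conditions: Ac2O, pyridine, DMAP (cat.), CH2Cl2, rt
Reagents that add atoms: acetic anhydride, CC(=O)OC(C)=O
Why: DMAP-catalysed O-acylation of the secondary benzylic alcohol proceeds at oxygen with retention at C7.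

**Compound list**

1 | (R)-4-benzyl-1,3-oxazolidin-2-one | O=C1N[C@H](Cc2ccccc2)CO1 | starting material
2 | methyl 4-chloro-4-oxobutanoate | COC(=O)CCC(Cl)=O | starting material
3 | methyl 4-[(4R)-4-benzyl-2-oxo-1,3-oxazolidin-3-yl]-4-oxobutanoate | COC(=O)CCC(=O)N1[C@H](Cc2ccccc2)COC1=O | intermediate
4 | 3,4,5-trimethoxybenzaldehyde | O=Cc1cc(OC)c(OC)c(OC)c1 | starting material
5 | methyl (3S,4R)-3-{[(4R)-4-benzyl-2-oxo-1,3-oxazolidin-3-yl]carbonyl}-4-(trimethylsilyloxy)-4-(3,4,5-trimethoxyphenyl)butanoate | COC(=O)C[C@@H]([C@@H](O[Si](C)(C)C)c1cc(OC)c(OC)c(OC)c1)C(=O)N1[C@H](Cc2ccccc2)COC1=O | intermediate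
6 | free aldol alcohol (4-hydroxy analogue of 5) | COC(=O)C[C@@H]([C@@H](O)c1cc(OC)c(OC)c(OC)c1)C(=O)N1[C@H](Cc2ccccc2)COC1=O | intermediate
7 | methyl (3S,4R)-3-{[(4R)-4-benzyl-2-oxo-1,3-oxazolidin-3-yl]carbonyl}-4-(tert-butyldimethylsilyloxy)-4-(3,4,5-trimethoxyphenyl)butanoate | COC(=O)C[C@@H]([C@@H](O[Si](C)(C)C(C)(C)C)c1cc(OC)c(OC)c(OC)c1)C(=O)N1[C@H](Cc2ccccc2)COC1=O | intermediate
8 | methyl (3R,4R)-4-(tert-butyldimethylsilyloxy)-3-(hydroxymethyl)-4-(3,4,5-trimethoxyphenyl)butanoate | COC(=O)C[C@H](CO)[C@@H](O[Si](C)(C)C(C)(C)C)c1cc(OC)c(OC)c(OC)c1 | intermediate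
9 | (4R)-4-[(R)-(tert-butyldimethylsilyloxy)(3,4,5-trimethoxyphenyl)methyl]oxolan-2-one | O=C1C[C@H](CO1)[C@@H](O[Si](C)(C)C(C)(C)C)c1cc(OC)c(OC)c(OC)c1 | intermediate
10 | trans-3-[(dimethylamino)methyl] derivative of 9 (Mannich base) | O=C1[C@H](CN(C)C)[C@H](CO1)[C@@H](O[Si](C)(C)C(C)(C)C)c1cc(OC)c(OC)c(OC)c1 | intermediate
11 | trimethylammonium iodide of 10 | O=C1[C@H](C[N+](C)(C)C)[C@H](CO1)[C@@H](O[Si](C)(C)C(C)(C)C)c1cc(OC)c(OC)c(OC)c1.[I-] | intermediate
12 | (4R)-4-[(R)-(tert-butyldimethylsilyloxy)(3,4,5-trimethoxyphenyl)methyl]-3-methylideneoxolan-2-one | C=C1C(=O)OC[C@@H]1[C@@H](O[Si](C)(C)C(C)(C)C)c1cc(OC)c(OC)c(OC)c1 | intermediate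
13 | (1E,3E)-buta-1,3-diene-1,4-diyl diacetate | CC(=O)O/C=C/C=C/OC(C)=O | starting material
14 | spirolactone cycloadduct, C1/C4 diacetate (acetoxy groups cis to each other and to C9) | O=C1OC[C@H]([C@@H](O[Si](C)(C)C(C)(C)C)c3cc(OC)c(OC)c(OC)c3)[C@]12C[C@H](OC(C)=O)C=C[C@@H]2OC(C)=O | intermediate
15 | spirolactone C1,C4-diol | O=C1OC[C@H]([C@@H](O[Si](C)(C)C(C)(C)C)c3cc(OC)c(OC)c(OC)c3)[C@]12C[C@H](O)C=C[C@@H]2O | intermediate
16 | C4-inverted 4-nitrobenzoate, C1-OH free | O=C1OC[C@H]([C@@H](O[Si](C)(C)C(C)(C)C)c3cc(OC)c(OC)c(OC)c3)[C@]12C[C@@H](OC(=O)c4ccc(cc4)[N+](=O)[O-])C=C[C@@H]2O | intermediate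
17 | C1 triethylsilyl ether of 16 | O=C1OC[C@H]([C@@H](O[Si](C)(C)C(C)(C)C)c3cc(OC)c(OC)c(OC)c3)[C@]12C[C@@H](OC(=O)c4ccc(cc4)[N+](=O)[O-])C=C[C@@H]2O[Si](CC)(CC)CC | intermediate
18 | C4 alcohol (4R), C1-OSiEt3 spirolactone | O=C1OC[C@H]([C@@H](O[Si](C)(C)C(C)(C)C)c3cc(OC)c(OC)c(OC)c3)[C@]12C[C@@H](O)C=C[C@@H]2O[Si](CC)(CC)CC | intermediate
19 | C4 methyl ether, C1-OSiEt3 spirolactone | O=C1OC[C@H]([C@@H](O[Si](C)(C)C(C)(C)C)c3cc(OC)c(OC)c(OC)c3)[C@]12C[C@@H](OC)C=C[C@@H]2O[Si](CC)(CC)CC | intermediate
20 | lactol of 19 (anomeric mixture) | OC1OC[C@H]([C@@H](O[Si](C)(C)C(C)(C)C)c3cc(OC)c(OC)c(OC)c3)[C@]12C[C@@H](OC)C=C[C@@H]2O[Si](CC)(CC)CC | intermediate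
21 | enol ether alcohol (E/Z mixture, E shown) | CO/C=C/[C@]1([C@H](CO)[C@@H](O[Si](C)(C)C(C)(C)C)c2cc(OC)c(OC)c(OC)c2)C[C@@H](OC)C=C[C@@H]1O[Si](CC)(CC)CC | intermediate
22 | C10 tosylate of 21 (E shown) | CO/C=C/[C@]1([C@H](COS(=O)(=O)c2ccc(C)cc2)[C@@H](O[Si](C)(C)C(C)(C)C)c2cc(OC)c(OC)c(OC)c2)C[C@@H](OC)C=C[C@@H]1O[Si](CC)(CC)CC | intermediate
23 | C8-methyl enol ether (E shown) | CO/C=C/[C@]1([C@H](C)[C@@H](O[Si](C)(C)C(C)(C)C)c2cc(OC)c(OC)c(OC)c2)C[C@@H](OC)C=C[C@@H]1O[Si](CC)(CC)CC | intermediate
24 | bicyclic lactol from C6–CH2–CHO and C1-OH (anomeric mixture) | OC1C[C@]2([C@H](C)[C@@H](O[Si](C)(C)C(C)(C)C)c3cc(OC)c(OC)c(OC)c3)C[C@@H](OC)C=C[C@@H]2O1 | intermediate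
25 | 6-allyl-4-methoxycyclohex-2-en-1-ol with the silylated side chain | C=CC[C@]1([C@H](C)[C@@H](O[Si](C)(C)C(C)(C)C)c2cc(OC)c(OC)c(OC)c2)C[C@@H](OC)C=C[C@@H]1O | intermediate
26 | megaphone tert-butyldimethylsilyl ether | C=CC[C@]1([C@H](C)[C@@H](O[Si](C)(C)C(C)(C)C)c2cc(OC)c(OC)c(OC)c2)C[C@@H](OC)C=CC1=O | intermediate
27 | megaphone | C=CC[C@]1([C@H](C)[C@@H](O)c2cc(OC)c(OC)c(OC)c2)C[C@@H](OC)C=CC1=O | intermediate
28 | megaphone acetate | C=CC[C@]1([C@H](C)[C@@H](OC(C)=O)c2cc(OC)c(OC)c(OC)c2)C[C@@H](OC)C=CC1=O | target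

**Step count and risks**

Total: 20 steps. Longest linear sequence: 20 steps (1 → 28).

Step 6. The cycloaddition may stall, or the endo preference may erode: the dienophile is activated only by a lactone carbonyl and is hindered at the neighbouring carbon, the diene is only moderately nucleophilic, and long heating invites polymerisation of 12. Fallback (polar, cationic cycloaddition instead of the neutral thermal one): setting out from 12, i-Bu2AlH at −78 °C should give the α-methylene lactol F1, and methanol with pyridinium p-toluenesulfonate its methyl acetal F2. Me3SiOTf (cat.) in CH2Cl2 at −78 °C ionises F2 to the cyclic vinyl oxocarbenium ion, a far stronger dienophile, which should take up 13 on the same face and give the spiro acetal diacetate F3. Aqueous acetic acid hydrolyses F3 to the lactol diacetate F4, and oxidation with (n-Pr)4N[RuO4] (cat.) and N-methylmorpholine N-oxide comes back to the route at 14.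

Step 13. Olefination of the lactol may fail because ring opening exposes an aldehyde flanked by the quaternary C6, so the bulky ylide may react slowly and the base may degrade the material instead. Fallback (full reduction and olefination of a free aldehyde): setting out from 19, LiAlH4 in THF should give the diol F5. One equivalent of TsCl in pyridine at −20 °C should sulfonylate the less hindered hydroxyl on C10 and give the monotosylate F6, which LiBHEt3 reduces to the C8-methyl neopentyl alcohol F7. Dess–Martin oxidation gives the aldehyde F8, which reacts with Ph3P=CHOMe more readily than the lactol and comes back to the route at 23.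

Step 8. The Mitsunobu inversion at an allylic carbinol may lose configurational purity through allylic transposition or elimination to a diene. Fallback (oxidation and reagent-controlled reduction instead of SN2 inversion): setting out from 15, MnO2 in CH2Cl2 should oxidise only the unhindered allylic C4 alcohol and give the hydroxy enone F9, and Et3SiOTf with 2,6-lutidine its C1 triethylsilyl ether F10. Reduction with (S)-2-methyl-CBS-oxazaborolidine (cat.) and catecholborane at −78 °C, with the alkene side acting as the large group, should deliver the 4R alcohol and come back to the route at 18.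

**Further compounds**

F1 | step 6 | α-methylene lactol from 12 (anomeric mixture) | C=C1C(O)OC[C@@H]1[C@@H](O[Si](C)(C)C(C)(C)C)c1cc(OC)c(OC)c(OC)c1
F2 | step 6 | methyl acetal of F1 | C=C1C(OC)OC[C@@H]1[C@@H](O[Si](C)(C)C(C)(C)C)c1cc(OC)c(OC)c(OC)c1
F3 | step 6 | spiro methyl acetal diacetate (acetal analogue of 14) | COC1OC[C@H]([C@@H](O[Si](C)(C)C(C)(C)C)c3cc(OC)c(OC)c(OC)c3)[C@]12C[C@H](OC(C)=O)C=C[C@@H]2OC(C)=O
F4 | step 6 | spiro lactol diacetate | OC1OC[C@H]([C@@H](O[Si](C)(C)C(C)(C)C)c3cc(OC)c(OC)c(OC)c3)[C@]12C[C@H](OC(C)=O)C=C[C@@H]2OC(C)=O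
F5 | step 13 | diol from reduction of 19 (C9H2OH and C10H2OH) | OC[C@]1([C@H](CO)[C@@H](O[Si](C)(C)C(C)(C)C)c2cc(OC)c(OC)c(OC)c2)C[C@@H](OC)C=C[C@@H]1O[Si](CC)(CC)CC
F6 | step 13 | C10 monotosylate of F5 | OC[C@]1([C@H](COS(=O)(=O)c2ccc(C)cc2)[C@@H](O[Si](C)(C)C(C)(C)C)c2cc(OC)c(OC)c(OC)c2)C[C@@H](OC)C=C[C@@H]1O[Si](CC)(CC)CC
F7 | step 13 | C8-methyl neopentyl alcohol | OC[C@]1([C@H](C)[C@@H](O[Si](C)(C)C(C)(C)C)c2cc(OC)c(OC)c(OC)c2)C[C@@H](OC)C=C[C@@H]1O[Si](CC)(CC)CC
F8 | step 13 | C9 aldehyde | O=C[C@]1([C@H](C)[C@@H](O[Si](C)(C)C(C)(C)C)c2cc(OC)c(OC)c(OC)c2)C[C@@H](OC)C=C[C@@H]1O[Si](CC)(CC)CC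
F9 | step 8 | spirolactone 4-oxo-2-en-1-ol (hydroxy enone) | O=C1OC[C@H]([C@@H](O[Si](C)(C)C(C)(C)C)c3cc(OC)c(OC)c(OC)c3)[C@]12CC(=O)C=C[C@@H]2O
F10 | step 8 | C1 triethylsilyl ether of F9 | O=C1OC[C@H]([C@@H](O[Si](C)(C)C(C)(C)C)c3cc(OC)c(OC)c(OC)c3)[C@]12CC(=O)C=C[C@@H]2O[Si](CC)(CC)CC
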